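All runs were generated by integration for substances that don't exist; noise was put on by code.

Read at 8.0 min, a flask shows two things at once: how far its living ends can carry it, and how much of that way they have gone. I keep the two apart for north, south-east, south and south-west.

| setting | dusk | dawn | north | south-east | south | south-west |
|---|---|---|---|---|---|---|
| free monomer | 10 mM | 10 mM | 10 mM | 10 mM | 10 mM | 10 mM |
| transfer agent | 1 mM | 1 mM | 1.00 mM | 1.00 mM | 1.00 mM | 1.00 mM |
| initiator | 10 µM | 15 µM | 20 µM | 20 µM | 20 µM | 20 µM |
| temperature | 25 °C | 50 °C | 70 °C |  | 30 °C | 50 °C |
| remark | run made earlier | run made earlier |  | at 30 °C until 4.0 min, from then on at 70 °C |  |  |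
| time |  |  | 8.0 min | 8.0 min | 8.0 min | 8.0 min |

| run | time / min | monomer in chains / % | free monomer / % |
|---|---|---|---|
| dusk | 10.0 | 22 | 79 |
| dusk | 20.0 | 32 | 72 |
| dusk | 30.0 | 37 | 66 |
| dusk | 40.0 | 34 | 62 |
| dusk | 50.0 | 37 | 60 |
| dusk | 60.0 | 37 | 59 |
| dawn | 2.50 | 39 | 57 |
| dawn | 5.00 | 54 | 45 |
| dawn | 8.00 | 67 | 40 |
| dawn | 10.0 | 63 | 34 |
| dawn | 15.0 | 67 | 31 |

(scatter of a reading: 2 percentage points)

- steps under discussion: free monomer + initiator -> living end + monomer in chains; living end + transfer agent -> dead chain; free monomer + living end -> monomer in chains + living end

- which flask leads in amount of monomer in chains, in percent of the free monomer charged ("all alike" within 1.5 percentage points) (north / south-east / south / south-west / all alike)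
- how much monomer in chains is there at the end, in percent of the free monomer charged: north
- how much monomer in chains is there at the end, in percent of the free monomer charged: south-east
- how much monomer in chains is there at the end, in percent of the free monomer charged: south
- how much monomer in chains is there at the end, in percent of the free monomer charged: south-west

I keep the books in initiator and follow one mole of it. Entry one: initiator takes a free monomer and opens a living end. Entry two: the living end adds free monomer and comes out unchanged, so it writes monomer in chains at no cost to itself. Entry three: a transfer agent turns it into a dead chain, and the account closes. Closing every account costs 2.00 % of the transfer agent in north, so the chance of dying per minute stays within that share of its starting value. At each fork the living end adds or dies, and adding takes a steady fraction of the free monomer per minute. Over its life, then, at one temperature, a living end lowers the logarithm of the free monomer by a fixed sum on average.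

So I call the reach the natural log of free monomer charged over free monomer at the stop, and I reckon it as initiator charge times a reach per initiator. Dusk ends at 59 %, which reads as 0.0528 µM⁻¹, and dawn ends at 31 %, which reads as 0.0781 µM⁻¹. Carrying the same factor per degree onward, I reckon for north a reach of 2.14, a ceiling of 88.2 %, and for south 1.14.

The early readings against those stops give the dying rate of living ends: 0.0487 min⁻¹ in dusk and 0.229 min⁻¹ in dawn. Carried the same way, north's 8.0 min spans 6.32 lives and south's 0.531, so north's free monomer should lie flat before the reading while south's is still falling. My figures are north 88.1 %, south-east 84.0 %, south 37.5 % and south-west 73.1 %.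

The forecast, resting on “The initiator is consumed and each chain dies by transfer, so conversion stalls.”, names north as leader with 88 %, south-east 83 %, south 39 % and south-west 74 %, and so differs from my figures at south-east, south and south-west.

The flasks give north 89.9 %, south-east 83.7 %, south 39.9 % and south-west 74.2 %, so north leads.

    free monomer + initiator → living end + monomer in chains (k = 5.20 M⁻¹ s⁻¹, Ea = 52.0 kJ mol⁻¹)
    living end + transfer agent → dead chain (kL = 3.80 M⁻¹ s⁻¹, Ea = 37.0 kJ mol⁻¹)
    free monomer + living end → monomer in chains + living end, rate k3*[living end]*[free monomer] (k = 310 M⁻¹ s⁻¹, Ea = 53.0 kJ mol⁻¹)
    (constants at 50 °C)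

North stops short of full conversion because of the step from living end and transfer agent to dead chain: with that step taken away, the same flask reaches >99.9 % instead of 89.9 %. At 80.0 min north holds 90.3 %, and its reach of 2.14 gave a ceiling of 88.2 %. With initiator and temperature held, I reckon the reach inversely with transfer agent, so north with 4.0 mM has a quarter of it, 0.534, which makes 41.4 %; that flask gives 44.0 %.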